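## The problem

Guaiane numbering is used for the sesquiterpene half (C1 and C5 ring fusion, C4 quaternary with methyl C15, C5=C6, C7 carrying carbinol C11, C10 carrying a methyl); C9' is the benzylic carbon and C1'–C6' the arene (C1' bonded to C9'). Face α is the face of the hydroazulene that carries H-1, face β the one that carries the C10 methyl.

The target joins a 3,5-diformylphloroglucinol to a bicyclo[5.3.0]dec-5-ene through one bond, C4–C9'. This bond links a fully substituted ring carbon to a tertiary benzylic carbon flanked by two ortho oxygens, so no displacement or cross-coupling will make it. C4 (R) and C9' (R) must be set relative to each other and to the remote centres C1, C7 and C10 (all R). Those three sit on a flexible cycloheptene and cannot direct C4 through space; in the target C9' on C4, C11 on C7 and H-1 all lie on the α face.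

The feature that makes the key step possible is that C4 is allylic to the ring-fusion double bond. The array C1'–C9'–C4–C5=C6 is a γ,δ-unsaturated acid if C1' is read as a carboxyl carbon. That is the retron of a [3,3] shift from a C6–O ester across a C4=C5 bond in the cyclopentene ring, and a C6 carbinol next to C7 can be set by substrate control.

A second latent feature is that C11–OH is homoallylic to C5=C6. This is the signature of an opened gem-dimethylcyclopropane fused at C6–C7, and it links the skeleton to commercial (−)-α-gurjunene 1, which already carries C1, C7 and C10.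

The tertiary alcohol ionises under acid, and the diformylphloroglucinol is sensitive to air, base and nucleophiles. Free phenols and aldehydes therefore have to come last.

## Retrosynthesis

**Formyl groups.** Target 26 is traced to silyl ether 25, and the two aryl–CHO bonds are cut to give phloroglucinol 23. The two free arene positions of 23 are equivalent, so double formylation has no regiochemical issue. Placing it late keeps the aldehydes away from enolates, organolithiums and hydride. The forward step must formylate twice without ionising C11–O, hence the silyl ether.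

**Arene ring.** The ring of 23 (through its bis-silyl ether 22) is cut at C1'–C6' and C2'–C3'. This gives the two-carbon siloxyalkyne 15 (C1', C2') and the four-carbon vinylketene precursor 17 (C3'–C6'). The neighbouring cut, C9'–C1', would need an aryl nucleophile or a benzylic cation at a neopentyl-type secondary carbon and would not preserve C9'. Growing the ring from a carbon already on C9' leaves that centre untouched and puts the three oxygens in place (C2' from the alkyne, C6' from the ketene carbonyl, C4' from 17). The forward reaction is a thermal benzannulation of a hindered but linear alkyne.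

**One-carbon homologation.** Siloxyalkyne 15 comes from methyl ester 12 by ester-to-ynolate homologation, and 12 from acid 11. This adds C2' and turns the carboxyl carbon into the nucleophilic alkyne carbon C1' in one operation. The migration must not disturb C9'.

**C4–C9' bond (key).** Acid 11 is cut at C4–C9' by an Ireland–Claisen retron to give ester 8, in which the alkene sits at C4=C5 and C6 carries the acyloxy group. Against a cation or quinone methide union at the same bond, this closed transition state sets C4 from the C6 carbinol and C9' from enolate geometry in one event. Ester 8 has one stereocentre fewer than 11, and C6 is readily corrected by oxidation and reduction. The forward step needs Z-selective enolisation and a chair transition state.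

**Ester and C6 carbinol.** Ester 8 comes from alcohol 6 and acid chloride 7. Alcohol 6 comes from enone 5 by hydride delivery anti to the C7 substituent, and 5 from hydroxy enone 4 by silylation. The C6 stereocentre is bought cheaply from C7.

**Cyclopropane.** Enone 4 is traced through diol 3 to α-gurjunene 1 by re-forming the C6–C11 bond. Oxidation of the C4=C5 bond of 1 triggers the cyclopropylcarbinyl-to-homoallyl opening, which creates C11–OH and C5=C6. An allylic oxidative transposition then moves the oxygen to C6. Three stereocentres (C1, C7, C10) and the whole carbon skeleton are purchased.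

## Roads not taken

**Alternative 1:** (the obvious one) cut C4–C9' as a cation–olefin union. Lewis-acid ionisation of benzylic alcohol A1 in the presence of 1 would have C4 attack the benzylic carbon, the cyclopropane open and water add at C11, giving A2. Formylation and demethylation would follow.
- It is shorter, but the open transition state offers no control of C9' relative to C4.
- The electrophile would have to approach C4 syn to C11, on the face shielded by the inner cyclopropane methyl. Cyclopropane-assisted attack is expected anti, which gives the wrong C4.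
- The intermediate cations can also close onto a phenol oxygen or rearrange.
- The chosen plan fixes both centres in one chair transition state whose face is set by a carbinol that can be corrected.

**Alternative 2:** keep the Claisen cut but carry the arene through it. Ester A3 of alcohol 6 with (2,4,6-trimethoxyphenyl)acetic acid would rearrange to acid A4, whose carboxyl group would then be turned into the isobutyl CH2.
- Arylacetate enolates prefer the geometry with aryl syn to the enolate oxygen. In the chair this puts the aryl group equatorial and gives A4 with C9' opposite to what the target needs.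
- Converting CO2H into CH2CHMe2 costs four to five steps through an epimerisable α-aryl aldehyde, with an electron-rich aryl group β to reactive centres (aryl shifts).
- The chosen plan uses a plain alkanoate whose enolate geometry can be steered either way, and needs no carbon–carbon surgery at C9'.

**Alternative 3:** build the hydroazulene de novo by cutting C6–C7. Enal A5, from (R)-citronellal, would close the seven-membered ring by a Lewis-acid carbonyl-ene reaction to dienol A6, which then needs Markovnikov hydration.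
- A5 needs about eight steps, with C1 set against C10 by catalyst control.
- Seven-membered ene closures are slow, and the C6/C7 relationship is not secured.
- α-Gurjunene delivers enone 5 in three steps with C1, C7, C10 and the C11 oxygen in place.

Key step: step 6

**Remarks on the chemistry.**
- Commercial (−)-α-gurjunene is taken to have the (1aR,4R,4aR,7bS) configuration, which maps onto 1R, 7R, 10R of the target.
- Cyclobutane-1,3-dione is taken as a catalogue compound.
- Compounds 2 and 3 are drawn as the products of attack anti to the cyclopropane (β face). Their C4/C5 configuration is erased in step 2.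
- Gu = (1R,4R,7R,10R)-11-(tert-butyldimethylsilyloxy)guai-5-en-4-yl.

## Steps

Step 1
Reactants: 1 (−)-α-gurjunene
Product: 3 (1R,4R,7R,10R)-guai-5-ene-4,11-diol, via 4β,5β-epoxyaromadendrane 2 (not isolated)
Conditions: mCPBA, THF–H2O (3:1), 0 °C; then HClO4 (cat.), 0 → 25 °C
Reagents that add atoms: 3-chloroperoxybenzoic acid OOC(=O)c1cccc(Cl)c1; water O
Why: Prilezhaev epoxidation of the only alkene, then acid-triggered ionisation at C5; the cyclopropylcarbinyl cation opens by C6–C11 cleavage (cyclopropylcarbinyl-to-homoallyl rearrangement) and water traps the tertiary C11 cation. C1, C7 and C10 are not touched, and ring capture of C11 by the C4 oxygen is impossible because C4 and C7 are trans on C5=C6.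

Step 2
Reactants: 3 (1R,4R,7R,10R)-guai-5-ene-4,11-diol
Product: 4 (1R,7S,10R)-11-hydroxyguai-4-en-6-one
Conditions: C5H5NH[CrO3Cl] (pyridinium chlorochromate), 4 Å MS, CH2Cl2, 25 °C
Reagents that add atoms: pyridinium chlorochromate [O-][Cr](=O)(=O)Cl.c1cc[nH+]cc1
Why: Babler–Dauben oxidative transposition: the tertiary allylic chromate ester shifts oxygen from C4 to C6 and the secondary ester is oxidised by hexavalent chromium to the enone. Any C6 allylic isomer formed in step 1 converges on the same enone, and the tertiary C11–OH is inert.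

Step 3
Reactants: 4 (1R,7S,10R)-11-hydroxyguai-4-en-6-one
Product: 5 (1R,7S,10R)-11-(tert-butyldimethylsilyloxy)guai-4-en-6-one
Conditions: TBSOTf, 2,6-lutidine, CH2Cl2, −78 → 0 °C
Reagents that add atoms: tert-butyldimethylsilyl triflate CC(C)(C)[Si](C)(C)OS(=O)(=O)C(F)(F)F
Why: Silylation of the tertiary alcohol with the silyl triflate; it removes the retro-aldol and dehydration liability of the β-hydroxy ketone and enlarges the C7 substituent for step 4.

Step 4
Reactants: 5 (1R,7S,10R)-11-(tert-butyldimethylsilyloxy)guai-4-en-6-one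
Product: 6 (1R,6R,7R,10R)-11-(tert-butyldimethylsilyloxy)guai-4-en-6-ol
Conditions: Li[HB(sec-Bu)3], THF, −78 °C; then H2O
Reagents that add atoms: none
Why: 1,2-Reduction of a β,β-disubstituted enone (no conjugate reduction); the bulky hydride should approach C6 anti to the adjacent α-oriented C7 substituent, from the β face. This gives the 6α alcohol (6R), cis to C7–C11 and pseudo-axial as step 6 requires.

Step 5
Reactants: 6 (1R,6R,7R,10R)-11-(tert-butyldimethylsilyloxy)guai-4-en-6-ol; 7 4-methylpentanoyl chloride
Product: 8 (1R,6R,7R,10R)-11-(tert-butyldimethylsilyloxy)guai-4-en-6-yl 4-methylpentanoate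
Conditions: pyridine, DMAP (cat.), CH2Cl2, 0 → 25 °C
Reagents that add atoms: none
Why: DMAP-catalysed acylation of the secondary allylic alcohol; the acyl group brings C9', the isobutyl group and the future C1'.

Step 6
Reactants: 8 (1R,6R,7R,10R)-11-(tert-butyldimethylsilyloxy)guai-4-en-6-yl 4-methylpentanoate
Product: 11 (2R)-2-Gu-4-methylpentanoic acid, via silyl ketene acetal 9 (not isolated), via silyl ester 10 (not isolated)
Conditions: LiN(i-Pr)2, THF–DMPU (4:1), −78 °C; TBSCl, −78 → 65 °C; then AcOH–THF–H2O, 25 °C
Reagents that add atoms: tert-butyldimethylsilyl chloride C[Si](C)(Cl)C(C)(C)C (silicon carried in 9 and 10 only, lost on work-up)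
Why: Ireland–Claisen rearrangement: deprotonation of 8 in the dipolar medium and O-silylation should give the (Z)-ketene acetal 9 (isobutyl syn to OSi), which undergoes a [3,3] shift through a chair transition state to silyl ester 10, hydrolysed to 11 on work-up. The closest known reaction type is the ester enolate Claisen rearrangement of allylic alkanoates onto a fully substituted alkene terminus, which forms vicinal quaternary and tertiary centres. No ring is closed; the C4–C9' bond forms, C6–O breaks and the double bond moves from C4=C5 to C5=C6. C4 is controlled by C6: the shift is suprafacial on the allyl unit, the seven-membered ring holds C7 pseudo-equatorial and the C6–O bond pseudo-axial on the α face, so C9' is delivered to the α face of C4 (4R). C9' is controlled by the ketene acetal geometry: in the chair the Z isomer places isobutyl equatorial and pointing away from the bicycle, with its hydrogen toward the cyclopentene, which gives 9'R. The step needs Z-selective enolisation (standard for simple alkanoates in THF–DMPU) and chair over boat (the boat would push the silyloxy group under C1–H and C2 on the α side). The C4 methyl group is cis to C6 and sits axial in the chair, which is tolerated.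

Step 7
Reactants: 11 (2R)-2-Gu-4-methylpentanoic acid
Product: 12 methyl (2R)-2-Gu-4-methylpentanoate
Conditions: MeI, K2CO3, DMF, 25 °C
Reagents that add atoms: iodomethane CI
Why: O-Alkylation of the carboxylate, the reliable way to esterify a hindered acid; the weak base does not epimerise the hindered C9'.

Step 8
Reactants: 12 methyl (2R)-2-Gu-4-methylpentanoate
Product: 15 triisopropyl{[(3R)-3-Gu-5-methylhex-1-yn-1-yl]oxy}silane, via dibromomethyl ketone 13 (not isolated), via lithium ynolate 14 (not isolated)
Conditions: CH2Br2, lithium 2,2,6,6-tetramethylpiperidide, THF, −78 °C; n-BuLi, −78 → 25 °C; TIPSCl, 0 °C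
Reagents that add atoms: dibromomethane BrCBr; triisopropylsilyl chloride CC(C)[Si](Cl)(C(C)C)C(C)C
Why: Kowalski ester homologation stopped at the ynolate: LiCHBr2 adds to the ester, the dibromo enolate undergoes Br/Li exchange and a 1,2-shift to ynolate 14, and the bulky silyl chloride silylates on oxygen. C9' is not a reacting centre and its configuration is kept.

Step 9
Reactants: 16 cyclobutane-1,3-dione
Product: 17 3-(triisopropylsilyloxy)cyclobut-2-en-1-one
Conditions: TIPSCl, imidazole, CH2Cl2, 0 °C
Reagents that add atoms: triisopropylsilyl chloride CC(C)[Si](Cl)(C(C)C)C(C)C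
Why: O-Silylation of the enol form of a vinylogous acid; 17 is moisture-sensitive and is used directly.

Step 10
Reactants: 15 triisopropyl{[(3R)-3-Gu-5-methylhex-1-yn-1-yl]oxy}silane; 17 3-(triisopropylsilyloxy)cyclobut-2-en-1-one
Product: 22 2-[(1R)-1-Gu-3-methylbutyl]-3,5-bis(triisopropylsilyloxy)phenol, via vinylketene 18 (not isolated), via vinylcyclobutenone 19 (not isolated), via dienylketene 20 (not isolated), via cyclohexadienone 21 (not isolated)
Conditions: PhMe, 110 °C (sealed tube)
Reagents that add atoms: none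
Why: Danheiser benzannulation: 4π opening of 17 to 18, [2+2] addition in which the nucleophilic alkyne carbon C1' bonds to the ketene carbonyl carbon (19), 4π opening to 20, 6π closure to 21 and tautomerisation. This places the alkyl group between OH and OSi with the third oxygen para, and no stereocentre is touched. Using an oxygenated cyclobutenone as the four-carbon partner is the least tested element of the route.

Step 11
Reactants: 22 2-[(1R)-1-Gu-3-methylbutyl]-3,5-bis(triisopropylsilyloxy)phenol
Product: 23 2-[(1R)-1-Gu-3-methylbutyl]benzene-1,3,5-triol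
Conditions: Bu4NF, AcOH, THF, 0 °C (argon)
Reagents that add atoms: none
Why: Buffered fluoride cleaves aryl silyl ethers far faster than the hindered tertiary alkyl silyl ether on C11; the air-sensitive triol is used at once.

Step 12
Reactants: 23 2-[(1R)-1-Gu-3-methylbutyl]benzene-1,3,5-triol
Product: 25 11-O-(tert-butyldimethylsilyl)macrocarpal D, via bis(iminium) salt 24 (not isolated)
Conditions: [Me2N=CHCl]Cl, MeCN, 0 → 25 °C; then H2O, 40 °C
Reagents that add atoms: (chloromethylene)dimethyliminium chloride C[N+](C)=CCl.[Cl-]; water O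
Why: Vilsmeier–Haack formylation of a phloroglucinol; the two free positions are equivalent and each is activated by three oxygens, so double substitution is expected before hydrolysis of 24. The tertiary alcohol is masked against the chloroiminium reagent.

Step 13
Reactants: 25 11-O-(tert-butyldimethylsilyl)macrocarpal D
Product: 26 (−)-macrocarpal D
Conditions: HF·pyridine, pyridine, THF, 0 → 25 °C
Reagents that add atoms: none
Why: Buffered fluoride desilylation of the tertiary silyl ether; the conditions are too weakly acidic to ionise the homoallylic tertiary alcohol and leave the hydrogen-bonded dialdehyde alone.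

## Compound list

1 | (−)-α-gurjunene, (1aR,4R,4aR,7bS)-1,1,4,7-tetramethyl-1a,2,3,4,4a,5,6,7b-octahydro-1H-cyclopropa[e]azulene | CC1=C2[C@H]3[C@@H](CC[C@@H](C)[C@H]2CC1)C3(C)C | starting material
2 | 4β,5β-epoxyaromadendrane (α-gurjunene 4,5-oxide) | C[C@]12O[C@@]13[C@H](CC2)[C@H](C)CC[C@@H]2[C@H]3C2(C)C | intermediate
3 | (1R,4R,7R,10R)-guai-5-ene-4,11-diol | O[C@]1(C)CC[C@H]2C1=C[C@H](C(C)(C)O)CC[C@H]2C | intermediate
4 | (1R,7S,10R)-11-hydroxyguai-4-en-6-one | CC1=C2C(=O)[C@H](C(C)(C)O)CC[C@@H](C)[C@H]2CC1 | intermediate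
5 | (1R,7S,10R)-11-(tert-butyldimethylsilyloxy)guai-4-en-6-one | CC1=C2C(=O)[C@H](C(C)(C)O[Si](C)(C)C(C)(C)C)CC[C@@H](C)[C@H]2CC1 | intermediate
6 | (1R,6R,7R,10R)-11-(tert-butyldimethylsilyloxy)guai-4-en-6-ol | CC1=C2[C@H](O)[C@H](C(C)(C)O[Si](C)(C)C(C)(C)C)CC[C@@H](C)[C@H]2CC1 | intermediate
7 | 4-methylpentanoyl chloride | CC(C)CCC(Cl)=O | starting material
8 | (1R,6R,7R,10R)-11-(tert-butyldimethylsilyloxy)guai-4-en-6-yl 4-methylpentanoate | CC1=C2[C@H](OC(=O)CCC(C)C)[C@H](C(C)(C)O[Si](C)(C)C(C)(C)C)CC[C@@H](C)[C@H]2CC1 | intermediate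
9 | (Z)-O-(tert-butyldimethylsilyl) ketene acetal of 8 | CC1=C2[C@H](O/C(O[Si](C)(C)C(C)(C)C)=C/CC(C)C)[C@H](C(C)(C)O[Si](C)(C)C(C)(C)C)CC[C@@H](C)[C@H]2CC1 | intermediate
10 | tert-butyldimethylsilyl (2R)-2-Gu-4-methylpentanoate | CC(C)C[C@@H](C(=O)O[Si](C)(C)C(C)(C)C)[C@@]1(C)CC[C@H]2C1=C[C@H](C(C)(C)O[Si](C)(C)C(C)(C)C)CC[C@H]2C | intermediate
11 | (2R)-2-Gu-4-methylpentanoic acid | CC(C)C[C@@H](C(=O)O)[C@@]1(C)CC[C@H]2C1=C[C@H](C(C)(C)O[Si](C)(C)C(C)(C)C)CC[C@H]2C | intermediate
12 | methyl (2R)-2-Gu-4-methylpentanoate | CC(C)C[C@@H](C(=O)OC)[C@@]1(C)CC[C@H]2C1=C[C@H](C(C)(C)O[Si](C)(C)C(C)(C)C)CC[C@H]2C | intermediate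
13 | (3R)-1,1-dibromo-3-Gu-5-methylhexan-2-one | CC(C)C[C@@H](C(=O)C(Br)Br)[C@@]1(C)CC[C@H]2C1=C[C@H](C(C)(C)O[Si](C)(C)C(C)(C)C)CC[C@H]2C | intermediate
14 | lithium (3R)-3-Gu-5-methylhex-1-yn-1-olate | CC(C)C[C@@H](C#C[O-])[C@@]1(C)CC[C@H]2C1=C[C@H](C(C)(C)O[Si](C)(C)C(C)(C)C)CC[C@H]2C.[Li+] | intermediate
15 | triisopropyl{[(3R)-3-Gu-5-methylhex-1-yn-1-yl]oxy}silane | CC(C)C[C@@H](C#CO[Si](C(C)C)(C(C)C)C(C)C)[C@@]1(C)CC[C@H]2C1=C[C@H](C(C)(C)O[Si](C)(C)C(C)(C)C)CC[C@H]2C | intermediate
16 | cyclobutane-1,3-dione | O=C1CC(=O)C1 | starting material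
17 | 3-(triisopropylsilyloxy)cyclobut-2-en-1-one | O=C1C=C(O[Si](C(C)C)(C(C)C)C(C)C)C1 | intermediate
18 | 3-(triisopropylsilyloxy)buta-1,3-dien-1-one | C=C(O[Si](C(C)C)(C(C)C)C(C)C)C=C=O | intermediate
19 | 2-[(1R)-1-Gu-3-methylbutyl]-3-(triisopropylsilyloxy)-4-[1-(triisopropylsilyloxy)ethenyl]cyclobut-2-en-1-one (either configuration at ring C4) | CC(C)C[C@@H](C1=C(O[Si](C(C)C)(C(C)C)C(C)C)C(C(=C)O[Si](C(C)C)(C(C)C)C(C)C)C1=O)[C@@]1(C)CC[C@H]2C1=C[C@H](C(C)(C)O[Si](C)(C)C(C)(C)C)CC[C@H]2C | intermediate
20 | (3E)-2-[(1R)-1-Gu-3-methylbutyl]-3,5-bis(triisopropylsilyloxy)hexa-1,3,5-trien-1-one | CC(C)C[C@@H](C(=C=O)/C(O[Si](C(C)C)(C(C)C)C(C)C)=C\C(=C)O[Si](C(C)C)(C(C)C)C(C)C)[C@@]1(C)CC[C@H]2C1=C[C@H](C(C)(C)O[Si](C)(C)C(C)(C)C)CC[C@H]2C | intermediate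
21 | 2-[(1R)-1-Gu-3-methylbutyl]-3,5-bis(triisopropylsilyloxy)cyclohexa-2,4-dien-1-one | CC(C)C[C@@H](C1=C(O[Si](C(C)C)(C(C)C)C(C)C)C=C(O[Si](C(C)C)(C(C)C)C(C)C)CC1=O)[C@@]1(C)CC[C@H]2C1=C[C@H](C(C)(C)O[Si](C)(C)C(C)(C)C)CC[C@H]2C | intermediate
22 | 2-[(1R)-1-Gu-3-methylbutyl]-3,5-bis(triisopropylsilyloxy)phenol | CC(C)C[C@@H](c1c(O)cc(O[Si](C(C)C)(C(C)C)C(C)C)cc1O[Si](C(C)C)(C(C)C)C(C)C)[C@@]1(C)CC[C@H]2C1=C[C@H](C(C)(C)O[Si](C)(C)C(C)(C)C)CC[C@H]2C | intermediate
23 | 2-[(1R)-1-Gu-3-methylbutyl]benzene-1,3,5-triol | CC(C)C[C@@H](c1c(O)cc(O)cc1O)[C@@]1(C)CC[C@H]2C1=C[C@H](C(C)(C)O[Si](C)(C)C(C)(C)C)CC[C@H]2C | intermediate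
24 | bis(N,N-dimethyliminium) dichloride corresponding to dialdehyde 25 | CC(C)C[C@@H](c1c(O)c(C=[N+](C)C)c(O)c(C=[N+](C)C)c1O)[C@@]1(C)CC[C@H]2C1=C[C@H](C(C)(C)O[Si](C)(C)C(C)(C)C)CC[C@H]2C.[Cl-].[Cl-] | intermediate
25 | 11-O-(tert-butyldimethylsilyl)macrocarpal D, 5-[(1R)-1-Gu-3-methylbutyl]-2,4,6-trihydroxybenzene-1,3-dicarbaldehyde | CC(C)C[C@@H](c1c(O)c(C=O)c(O)c(C=O)c1O)[C@@]1(C)CC[C@H]2C1=C[C@H](C(C)(C)O[Si](C)(C)C(C)(C)C)CC[C@H]2C | intermediate
26 | (−)-macrocarpal D | CC(C)C[C@@H](c1c(O)c(C=O)c(O)c(C=O)c1O)[C@@]1(C)CC[C@H]2C1=C[C@H](C(C)(C)O)CC[C@H]2C | target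

## Step count and least certain steps

Total: 13 steps. Longest linear sequence: 12 steps (steps 1–8 and 10–13 from 1); step 9 is a one-step side branch.

**Step 6 (key).** The Z-selectivity of enolisation may erode, or the boat transition state may leak in, and either would scramble C9'. The ketene acetal may also decompose before the slow shift onto the fully substituted C4. The fallback sets out from 6 and returns at 11, and sets the two centres one after the other. Alcohol 6 is acetylated (Ac2O, DMAP) to the acetate F1. Ireland–Claisen rearrangement of its unsubstituted ketene acetal (LiN(i-Pr)2, Me3SiCl, THF, −78 → 60 °C) involves no enolate geometry and is less crowded; it gives the C4 acetic acid F2 with C4 still fixed by C6. F2 is coupled through its pivaloyl mixed anhydride with lithiated (R)-4-benzyloxazolidin-2-one to the imide F3. NaN(SiMe3)2 and 3-iodo-2-methylpropene alkylate the Z-enolate anti to the benzyl group to give the methallyl imide F4 (9'R by auxiliary control). Hydrogenation of the 1,1-disubstituted alkene over RhCl(PPh3)3, which leaves the hindered C5=C6 bond, gives the isobutyl imide F5, and LiOH/H2O2 releases acid 11.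

**Step 10.** Electrocyclic opening of 17, a vinylogous silyl ester stabilised in its ground state, may be slower than the thermal 1,3-silyl shift of 15 to a silylketene. Vinylketene 18 may also dimerise faster than it adds to the hindered alkyne carbon. The fallback sets out from 15 and returns at 25, and generates an oxygenated vinylketene by a different reaction at low temperature. 1,4-Dehydrochlorination of (E)-3-methoxybut-2-enoyl chloride with Et3N in the presence of 15 gives 3-methoxybuta-1,3-dien-1-one F6 (not isolated). Cycloaddition and warming to 80 °C complete the same cascade to the methoxy phenol F7. Bu4NF/AcOH gives the resorcinol monomethyl ether F8. Formylation as in step 12 gives, through the bis(iminium) salt F9, the dialdehyde F10. Its methoxy group is then flanked by two formyl groups and is cleaved with chelation assistance by MgI2·OEt2 to give 25.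

**Step 8.** Addition of LiCHBr2 to the neopentyl-type ester may be slow, which would let the amide base enolise C9' (epimerisation) or leave the rearrangement incomplete. The fallback sets out from 12 and returns at 15. Reduction with i-Bu2AlH (CH2Cl2, −78 °C) gives the aldehyde F11. Ohira–Bestmann alkynylation (dimethyl (1-diazo-2-oxopropyl)phosphonate, K2CO3, MeOH) gives the terminal alkyne F12. Lithiation (n-BuLi), oxidation of the lithium acetylide with LiOO-t-Bu to ynolate 14 and silylation with TIPSCl give 15.

**Step 1.** The C11 cation may partition between water capture and elimination, and the tertiary allylic alcohol may ionise further under the protic conditions. The fallback sets out from 1 and returns at 4, and avoids strong acid. Hydroxyselenation (N-(phenylseleno)phthalimide, H2O, CH2Cl2) opens the vinylcyclopropane in the same sense and gives the tertiary allylic selenide F13. H2O2/pyridine forms the selenoxide F14 (not isolated), whose [2,3] shift and hydrolysis deliver the 6,11-diol F15. MnO2 oxidises the secondary allylic alcohol to 4; the C6 configuration of F15 is of no consequence.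

**Step 4.** Facial selectivity of hydride delivery to the flexible cycloheptenone may be poor, and the 6β alcohol would relay the wrong configuration to C4. The fallback sets out from 5 and returns at 8. The 6β alcohol F16 is not discarded: Mitsunobu esterification with 4-methylpentanoic acid (PPh3, DIAD, PhMe) inverts C6 and gives ester 8 directly.

## Further compounds

F1 | step 6 | (1R,6R,7R,10R)-11-(tert-butyldimethylsilyloxy)guai-4-en-6-yl acetate | CC1=C2[C@H](OC(C)=O)[C@H](C(C)(C)O[Si](C)(C)C(C)(C)C)CC[C@@H](C)[C@H]2CC1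
F2 | step 6 | 2-Gu-acetic acid | OC(=O)C[C@@]1(C)CC[C@H]2C1=C[C@H](C(C)(C)O[Si](C)(C)C(C)(C)C)CC[C@H]2C
F3 | step 6 | (4R)-4-benzyl-3-(2-Gu-acetyl)oxazolidin-2-one | O=C(C[C@@]1(C)CC[C@H]2C1=C[C@H](C(C)(C)O[Si](C)(C)C(C)(C)C)CC[C@H]2C)N1[C@H](Cc2ccccc2)COC1=O
F4 | step 6 | (4R)-4-benzyl-3-[(2R)-2-Gu-4-methylpent-4-enoyl]oxazolidin-2-one | CC(=C)C[C@@H](C(=O)N1[C@H](Cc2ccccc2)COC1=O)[C@@]1(C)CC[C@H]2C1=C[C@H](C(C)(C)O[Si](C)(C)C(C)(C)C)CC[C@H]2C
F5 | step 6 | (4R)-4-benzyl-3-[(2R)-2-Gu-4-methylpentanoyl]oxazolidin-2-one | CC(C)C[C@@H](C(=O)N1[C@H](Cc2ccccc2)COC1=O)[C@@]1(C)CC[C@H]2C1=C[C@H](C(C)(C)O[Si](C)(C)C(C)(C)C)CC[C@H]2C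
F6 | step 10 | 3-methoxybuta-1,3-dien-1-one | COC(=C)C=C=O
F7 | step 10 | 2-[(1R)-1-Gu-3-methylbutyl]-5-methoxy-3-(triisopropylsilyloxy)phenol | CC(C)C[C@@H](c1c(O)cc(OC)cc1O[Si](C(C)C)(C(C)C)C(C)C)[C@@]1(C)CC[C@H]2C1=C[C@H](C(C)(C)O[Si](C)(C)C(C)(C)C)CC[C@H]2C
F8 | step 10 | 2-[(1R)-1-Gu-3-methylbutyl]-5-methoxybenzene-1,3-diol | CC(C)C[C@@H](c1c(O)cc(OC)cc1O)[C@@]1(C)CC[C@H]2C1=C[C@H](C(C)(C)O[Si](C)(C)C(C)(C)C)CC[C@H]2C
F9 | step 10 | bis(N,N-dimethyliminium) dichloride corresponding to dialdehyde F10 | CC(C)C[C@@H](c1c(O)c(C=[N+](C)C)c(OC)c(C=[N+](C)C)c1O)[C@@]1(C)CC[C@H]2C1=C[C@H](C(C)(C)O[Si](C)(C)C(C)(C)C)CC[C@H]2C.[Cl-].[Cl-]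
F10 | step 10 | 5-[(1R)-1-Gu-3-methylbutyl]-4,6-dihydroxy-2-methoxybenzene-1,3-dicarbaldehyde | CC(C)C[C@@H](c1c(O)c(C=O)c(OC)c(C=O)c1O)[C@@]1(C)CC[C@H]2C1=C[C@H](C(C)(C)O[Si](C)(C)C(C)(C)C)CC[C@H]2C
F11 | step 8 | (2R)-2-Gu-4-methylpentanal | CC(C)C[C@@H](C=O)[C@@]1(C)CC[C@H]2C1=C[C@H](C(C)(C)O[Si](C)(C)C(C)(C)C)CC[C@H]2C
F12 | step 8 | (3S)-3-Gu-5-methylhex-1-yne | CC(C)C[C@@H](C#C)[C@@]1(C)CC[C@H]2C1=C[C@H](C(C)(C)O[Si](C)(C)C(C)(C)C)CC[C@H]2C
F13 | step 1 | (1R,7R,10R)-4β-(phenylselanyl)guai-5-en-11-ol | c1ccccc1[Se][C@]1(C)CC[C@H]2C1=C[C@H](C(C)(C)O)CC[C@H]2C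
F14 | step 1 | selenoxide of F13 (either configuration at selenium) | O=[Se](c1ccccc1)[C@]1(C)CC[C@H]2C1=C[C@H](C(C)(C)O)CC[C@H]2C
F15 | step 1 | (1R,6S,7R,10R)-guai-4-ene-6,11-diol | CC1=C2[C@@H](O)[C@H](C(C)(C)O)CC[C@@H](C)[C@H]2CC1
F16 | step 4 | (1R,6S,7R,10R)-11-(tert-butyldimethylsilyloxy)guai-4-en-6-ol | CC1=C2[C@@H](O)[C@H](C(C)(C)O[Si](C)(C)C(C)(C)C)CC[C@@H](C)[C@H]2CC1
A1 | alternative 1 | 3-methyl-1-(2,4,6-trimethoxyphenyl)butan-1-ol (racemic) | COc1cc(OC)c(C(O)CC(C)C)c(OC)c1
A2 | alternative 1 | 2-[(1R,4R,7R,10R)-4-[(1R)-3-methyl-1-(2,4,6-trimethoxyphenyl)butyl]guai-5-en-11-yl] alcohol (dideformyl tri-O-methyl macrocarpal D) | CC(C)C[C@@H](c1c(OC)cc(OC)cc1OC)[C@@]1(C)CC[C@H]2C1=C[C@H](C(C)(C)O)CC[C@H]2C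
A3 | alternative 2 | (1R,6R,7R,10R)-11-(tert-butyldimethylsilyloxy)guai-4-en-6-yl (2,4,6-trimethoxyphenyl)acetate | CC1=C2[C@H](OC(=O)Cc3c(OC)cc(OC)cc3OC)[C@H](C(C)(C)O[Si](C)(C)C(C)(C)C)CC[C@@H](C)[C@H]2CC1
A4 | alternative 2 | (2S)-2-Gu-2-(2,4,6-trimethoxyphenyl)acetic acid | COc1cc(OC)cc(OC)c1[C@@H](C(=O)O)[C@@]1(C)CC[C@H]2C1=C[C@H](C(C)(C)O[Si](C)(C)C(C)(C)C)CC[C@H]2C
A5 | alternative 3 | (5R)-2-methyl-5-[(2R)-6-methylhept-5-en-2-yl]cyclopent-1-ene-1-carbaldehyde | O=CC1=C(C)CC[C@@H]1[C@H](C)CCC=C(C)C
A6 | alternative 3 | (1R,6R,7S,10R)-guaia-4,11-dien-6-ol | CC1=C2[C@H](O)[C@H](C(C)=C)CC[C@@H](C)[C@H]2CC1
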